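The route rests on cutting the C3–C3a bond of the dihydrofuran ring. C3 is an unsubstituted methylene beside the C2 stereocentre. C3, C2 and the side-chain carbinol carbon therefore correspond to the methyl, carbinol and carboxyl carbons of lactate, while O1 is a phloroglucinol oxygen. In one operation, a palladium-catalysed arylation of a methyl C–H bond by the neighbouring aryl bromide forms C3–C3a and closes the ring, leaving C2 untouched. The precursor is the (S)-configured sec-alkyl ether of 2-bromo-3,5-bis(methoxymethoxy)phenol, whose ether carbon bears the methyl group and a CMe2OSiEt3 group. The prenyl (C5) and acyl (C7) groups follow by two directed lithiations.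

Key step: step 6

Remark: bicyclic compounds carry benzofuran numbering (O1, C2, C3, C3a, C4–C7, C7a). C2 of the target is (S), and because the Mitsunobu step inverts and expels the lactate oxygen, the (R)-lactate ester is the correct enantiomer.

Step 1
Reactants: 1 phloroglucinol (benzene-1,3,5-triol)
Product: 2 3,5-bis(methoxymethoxy)phenol
Conditions: MOMCl (2.0 equiv), i-Pr2NEt (2.2 equiv), CH2Cl2–THF, 0 °C → rt; chromatography
Reagents that add atoms: chloromethyl methyl ether (MOMCl), COCCl
Why: Base-mediated O-alkylation (MOM acetal formation) of the threefold symmetric triphenol with two equivalents of MOMCl should give a statistical mixture of ethers that differ by one free OH each, so the bis-ether can be separated by chromatography.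

Step 2
Reactants: 2 3,5-bis(methoxymethoxy)phenol
Product: 3 2-bromo-3,5-bis(methoxymethoxy)phenol
Conditions: NBS (1.0 equiv, slow addition), i-Pr2NH (10 mol %), CH2Cl2, −78 → 0 °C
Reagents that add atoms: N-bromosuccinimide (NBS), O=C1CCC(=O)N1Br
Why: In this amine-catalysed ortho-bromination of a phenol, the N-bromoamine formed in situ is hydrogen-bonded to the phenolic OH and delivers bromine to the adjacent C2 (equivalent to C6), whereas C4 is screened by two MOM ethers, and one equivalent of NBS at low temperature should hold the electron-rich ring at monobromination.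

Step 3
Reactants: 3 2-bromo-3,5-bis(methoxymethoxy)phenol; 4 methyl (R)-lactate
Product: 5 methyl (2S)-2-[2-bromo-3,5-bis(methoxymethoxy)phenoxy]propanoate
Conditions: PPh3 (1.3 equiv), DIAD (1.3 equiv), THF, 0 °C → rt
Reagents that add atoms: none
Why: In this Mitsunobu etherification the acidic bromophenol displaces the oxyphosphonium group of the activated α-hydroxy ester by SN2, so the (R) carbinol carbon is inverted to the (S) aryloxy carbon that becomes C2, and the lactate oxygen leaves as Ph3P=O.

Step 4
Reactants: 5 methyl (2S)-2-[2-bromo-3,5-bis(methoxymethoxy)phenoxy]propanoate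
Product: 7 (3S)-3-[2-bromo-3,5-bis(methoxymethoxy)phenoxy]-2-methylbutan-2-ol, via methyl ketone 6 (not isolated)
Conditions: MeMgBr (3.0 equiv), THF, −20 → 0 °C (ester added to the Grignard reagent); aq NH4Cl
Reagents that add atoms: methylmagnesium bromide, C[Mg]Br
Why: In this double Grignard addition to an ester, the transient ketone 6 is more electrophilic than 5 and is consumed at once by the excess reagent, which leaves little time for enolisation at the stereocentre, and MeMgBr does not exchange with the aryl bromide.

Step 5
Reactants: 7 (3S)-3-[2-bromo-3,5-bis(methoxymethoxy)phenoxy]-2-methylbutan-2-ol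
Product: 8 (S)-2-bromo-1,5-bis(methoxymethoxy)-3-{[3-methyl-3-(triethylsilyloxy)butan-2-yl]oxy}benzene
Conditions: TESOTf (1.2 equiv), 2,6-lutidine (2.0 equiv), CH2Cl2, −78 → 0 °C
Reagents that add atoms: triethylsilyl trifluoromethanesulfonate (TESOTf), CC[Si](CC)(CC)OS(=O)(=O)C(F)(F)F
Why: Silyl triflate silylation of a hindered tertiary alcohol, run with only a small excess of TESOTf at low temperature, should leave the MOM acetals untouched, and TES is chosen because it withstands carbonate at 140 °C and n-BuLi yet is cleaved by the mild acid of the last step.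

Step 6
Reactants: 8 (S)-2-bromo-1,5-bis(methoxymethoxy)-3-{[3-methyl-3-(triethylsilyloxy)butan-2-yl]oxy}benzene
Product: 9 (2S)-4,6-bis(methoxymethoxy)-2-[2-(triethylsilyloxy)propan-2-yl]-2,3-dihydro-1-benzofuran
Conditions: Pd(OAc)2 (5 mol %), PCy3·HBF4 (10 mol %), CsOPiv (30 mol %), Cs2CO3 (1.5 equiv), degassed mesitylene, 140 °C
Reagents that add atoms: none
Why: Zerovalent palladium carrying PCy3, formed in situ from Pd(OAc)2, inserts into the C–Br bond, pivalate replaces bromide on the divalent arylpalladium species, and the bound carboxylate removes a hydrogen of the ether methyl group by concerted metalation–deprotonation while Cs2CO3 takes up the acid. The closest known reaction type is the pivalate-assisted intramolecular C(sp3)–H arylation that converts o-bromoaryl tert-alkyl ethers into 2,2-dialkyl-2,3-dihydrobenzofurans and N-(sec-alkyl)-2-bromoanilides into 2-substituted indolines, the nitrogen cases showing that a hydrogen on the heteroatom-bearing carbon is tolerated. The dihydrofuran ring closes by C(sp2)–C(sp3) reductive elimination from the six-membered palladacycle (Pd, C3a, C7a, O1, C2, C3), which forms C3–C3a. No stereocentre is created, and since no bond at C2 is broken the (S) configuration set in step 3 is carried into 9. The selectivity needed is among C–H bonds: only the C2 methyl group offers a primary C–H through a six-membered palladacycle, whereas C2–H and the O–CH2–O hydrogens of the neighbouring MOM ether would give five-membered palladacycles that could only collapse to four-membered rings and should therefore revert, and the CMe2 methyls and the MOM OCH3 would need seven-membered ones. The bulky CMe2OSiEt3 group stands in for the quaternary carbon of the known substrates by turning the methyl group toward the metal, the silyl ether prevents C–O coupling of the alcohol, and the carbonate keeps the medium basic so that the MOM and TES groups should survive 140 °C.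

Step 7
Reactants: 9 (2S)-4,6-bis(methoxymethoxy)-2-[2-(triethylsilyloxy)propan-2-yl]-2,3-dihydro-1-benzofuran; 10 1-bromo-3-methylbut-2-ene (prenyl bromide)
Product: 12 (2S)-4,6-bis(methoxymethoxy)-5-(3-methylbut-2-en-1-yl)-2-[2-(triethylsilyloxy)propan-2-yl]-2,3-dihydro-1-benzofuran, via 5-lithio species 11 (not isolated)
Conditions: n-BuLi (1.15 equiv), THF, 0 °C; then 10 (1.5 equiv), −78 °C → rt
Reagents that add atoms: n-butyllithium, [Li]CCCC (supplies the lithium of 11 only)
Why: In this directed ortho-metalation followed by SN2 allylation, C5–H lies between two chelating MOM ethers and should be removed faster than C7–H, which has only one MOM neighbour, and the aryllithium attacks the unhindered primary carbon of prenyl bromide.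

Step 8
Reactants: 13 3-(4-methoxyphenyl)propanoic acid
Product: 15 N-methoxy-3-(4-methoxyphenyl)-N-methylpropanamide, via acyl imidazolide 14 (not isolated)
Conditions: CDI (1.1 equiv), CH2Cl2, rt; then MeNH(OMe)·HCl (1.3 equiv), rt
Reagents that add atoms: N,O-dimethylhydroxylamine hydrochloride, CNOC.Cl; 1,1'-carbonyldiimidazole (CDI), O=C(n1ccnc1)n1ccnc1 (supplies the imidazolyl group of 14 only)
Why: In this amide coupling through an acyl imidazolide, CDI activates the acid with loss of CO2, and the amine, freed from its hydrochloride by the liberated imidazole, is acylated to the Weinreb amide.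

Step 9
Reactants: 12 (2S)-4,6-bis(methoxymethoxy)-5-(3-methylbut-2-en-1-yl)-2-[2-(triethylsilyloxy)propan-2-yl]-2,3-dihydro-1-benzofuran; 15 N-methoxy-3-(4-methoxyphenyl)-N-methylpropanamide
Product: 18 1-[(2S)-4,6-bis(methoxymethoxy)-5-(3-methylbut-2-en-1-yl)-2-[2-(triethylsilyloxy)propan-2-yl]-2,3-dihydro-1-benzofuran-7-yl]-3-(4-methoxyphenyl)propan-1-one, via 7-lithio species 16 (not isolated), via lithium hemiaminal 17 (not isolated)
Conditions: n-BuLi (1.2 equiv), THF, 0 °C; then 15 (1.3 equiv), −78 → 0 °C; aq NH4Cl
Reagents that add atoms: n-butyllithium, [Li]CCCC (supplies the lithium of 16 and 17 only)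
Why: In this directed ortho-metalation and Weinreb ketone synthesis, C7–H is the only hydrogen left on the benzofuran benzene ring and is flanked by O1 and the C6 MOM ether, the prenyl CH2 hydrogens are held near the ring plane by the two flanking MOM ethers and so gain little benzylic acidity, and the chelated adduct 17 persists until the quench so that no second addition occurs.

Step 10
Reactants: 18 1-[(2S)-4,6-bis(methoxymethoxy)-5-(3-methylbut-2-en-1-yl)-2-[2-(triethylsilyloxy)propan-2-yl]-2,3-dihydro-1-benzofuran-7-yl]-3-(4-methoxyphenyl)propan-1-one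
Product: 19 1-[(2S)-4,6-dihydroxy-2-(2-hydroxypropan-2-yl)-5-(3-methylbut-2-en-1-yl)-2,3-dihydro-1-benzofuran-7-yl]-3-(4-methoxyphenyl)propan-1-one (CNP0150199.1)
Conditions: 3 M aq HCl–MeOH (1:10), rt → 40 °C, stopped at full conversion
Reagents that add atoms: none
Why: In this acid-catalysed acetal and silyl ether solvolysis, the two phenolic MOM ethers (the one at C6 assisted by the neighbouring carbonyl) and the tertiary TES ether cleave in dilute methanolic HCl, conditions under which ortho-prenylated acylphloroglucinols are known to persist without chroman formation, and no bond at C2 is involved.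

Compound list
1 | phloroglucinol | Oc1cc(O)cc(O)c1 | starting material
2 | 3,5-bis(methoxymethoxy)phenol | COCOc1cc(O)cc(OCOC)c1 | intermediate
3 | 2-bromo-3,5-bis(methoxymethoxy)phenol | COCOc1cc(O)c(Br)c(OCOC)c1 | intermediate
4 | methyl (R)-lactate | COC(=O)[C@@H](C)O | starting material
5 | methyl (2S)-2-[2-bromo-3,5-bis(methoxymethoxy)phenoxy]propanoate | COCOc1cc(OCOC)c(Br)c(c1)O[C@@H](C)C(=O)OC | intermediate
6 | (3S)-3-[2-bromo-3,5-bis(methoxymethoxy)phenoxy]butan-2-one (methyl ketone, not isolated) | COCOc1cc(OCOC)c(Br)c(c1)O[C@@H](C)C(C)=O | intermediate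
7 | (3S)-3-[2-bromo-3,5-bis(methoxymethoxy)phenoxy]-2-methylbutan-2-ol | COCOc1cc(OCOC)c(Br)c(c1)O[C@@H](C)C(C)(C)O | intermediate
8 | (S)-2-bromo-1,5-bis(methoxymethoxy)-3-{[3-methyl-3-(triethylsilyloxy)butan-2-yl]oxy}benzene | COCOc1cc(OCOC)c(Br)c(c1)O[C@@H](C)C(C)(C)O[Si](CC)(CC)CC | intermediate
9 | (2S)-4,6-bis(methoxymethoxy)-2-[2-(triethylsilyloxy)propan-2-yl]-2,3-dihydro-1-benzofuran | COCOc1cc(OCOC)c2c(c1)O[C@H](C(C)(C)O[Si](CC)(CC)CC)C2 | intermediate
10 | 1-bromo-3-methylbut-2-ene (prenyl bromide) | CC(C)=CCBr | starting material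
11 | 5-lithio derivative of 9 (not isolated) | COCOc1c([Li])c(OCOC)c2c(c1)O[C@H](C(C)(C)O[Si](CC)(CC)CC)C2 | intermediate
12 | (2S)-4,6-bis(methoxymethoxy)-5-(3-methylbut-2-en-1-yl)-2-[2-(triethylsilyloxy)propan-2-yl]-2,3-dihydro-1-benzofuran | COCOc1c(CC=C(C)C)c(OCOC)c2c(c1)O[C@H](C(C)(C)O[Si](CC)(CC)CC)C2 | intermediate
13 | 3-(4-methoxyphenyl)propanoic acid | COc1ccc(CCC(=O)O)cc1 | starting material
14 | 1-(imidazol-1-yl)-3-(4-methoxyphenyl)propan-1-one (acyl imidazolide, not isolated) | COc1ccc(CCC(=O)n2ccnc2)cc1 | intermediate
15 | N-methoxy-3-(4-methoxyphenyl)-N-methylpropanamide | COc1ccc(CCC(=O)N(C)OC)cc1 | intermediate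
16 | 7-lithio derivative of 12 (not isolated) | COCOc1c(CC=C(C)C)c(OCOC)c2c(c1[Li])O[C@H](C(C)(C)O[Si](CC)(CC)CC)C2 | intermediate
17 | lithium hemiaminal from 16 and 15 (tetrahedral adduct, not isolated) | COCOc1c(CC=C(C)C)c(OCOC)c2c(c1C(O[Li])(CCc3ccc(OC)cc3)N(C)OC)O[C@H](C(C)(C)O[Si](CC)(CC)CC)C2 | intermediate
18 | 1-[(2S)-4,6-bis(methoxymethoxy)-5-(3-methylbut-2-en-1-yl)-2-[2-(triethylsilyloxy)propan-2-yl]-2,3-dihydro-1-benzofuran-7-yl]-3-(4-methoxyphenyl)propan-1-one | COCOc1c(CC=C(C)C)c(OCOC)c2c(c1C(=O)CCc3ccc(OC)cc3)O[C@H](C(C)(C)O[Si](CC)(CC)CC)C2 | intermediate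
19 | 1-[(2S)-4,6-dihydroxy-2-(2-hydroxypropan-2-yl)-5-(3-methylbut-2-en-1-yl)-2,3-dihydro-1-benzofuran-7-yl]-3-(4-methoxyphenyl)propan-1-one | COc1ccc(CCC(=O)c2c(O)c(CC=C(C)C)c(O)c3c2O[C@H](C(C)(C)O)C3)cc1 | target

Total step count: 10.
Longest linear sequence: 9 (steps 1–7, 9 and 10). Step 8 is a one-step side branch.

Steps most likely to fail

1. Step 6 (key step).
- What may go wrong: the crowded, electron-rich arylpalladium intermediate may lose bromine by protodepalladation. Palladium may migrate onto the neighbouring O–CH2–O group. The palladacycle may lose a β-hydride, because C2 bears hydrogen.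
- Fallback: the ring is closed at C2–O1 instead of C3–C3a, using known chemistry only. It sets out from 3 and comes back at 9.
- Treatment of 3 with n-BuLi (2.1 equiv, THF, −78 °C) forms the phenoxide and then exchanges bromine for lithium. C-alkylation with 10 gives 3,5-bis(methoxymethoxy)-2-(3-methylbut-2-en-1-yl)phenol F1.
- TBSCl and imidazole in DMF give its tert-butyldimethylsilyl ether F2.
- Shi epoxidation follows, with 1,2:4,5-di-O-isopropylidene-β-D-erythro-2,3-hexodiulo-2,6-pyranose, KHSO5 (as 2KHSO5·KHSO4·K2SO4) and K2CO3 in MeCN–dimethoxymethane–water at 0 °C. By the spiro transition-state model this should give the (R)-epoxide F3.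
- TBAF in THF frees the phenoxide, which opens the epoxide at its secondary carbon in a 5-exo-tet closure with inversion. This gives (S)-2-[4,6-bis(methoxymethoxy)-2,3-dihydro-1-benzofuran-2-yl]propan-2-ol F4.
- Silylation as in step 5 gives 9.

2. Step 9.
- What may go wrong: deprotonation may compete at the allylic–benzylic CH2 of the prenyl group or at C3. A proton may also transfer from the α-CH2 of 15 to the aryllithium, so that 12 is simply returned.
- Fallback: C7 is functionalised first and by halogen–metal exchange, and the ketone is unveiled by oxidation. It sets out from 9 and comes back at 18.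
- NBS (1.0 equiv, CH2Cl2, −78 → 0 °C) should brominate 9 at C7, the less screened of the two free positions. The analogy is 5,7-dialkoxychromans, which brominate next to the ring oxygen. This gives the 7-bromide F5.
- Bromine–lithium exchange with n-BuLi at −78 °C and addition to commercial 3-(4-methoxyphenyl)propanal give the C7 carbinol F6. Both epimers at the carbinol carbon are acceptable.
- n-BuLi (2.2 equiv, THF, 0 °C) forms the alkoxide and then lithiates C5, the only C–H left on that ring. Alkylation with 10 gives the 5-prenyl carbinol F7.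
- Dess–Martin oxidation gives 18.
- This order also removes the dependence on the C5/C7 selectivity of step 7.

3. Step 10.
- What may go wrong: acid may induce addition of the C4 or C6 hydroxyl group to the prenyl double bond (chroman formation). The tertiary carbinol may ionise before the last MOM group has left.
- Fallback: silyl transfer and then fluoride replace proton-catalysed solvolysis. It sets out from 18 and comes back at 19.
- TMSOTf and 2,2'-bipyridyl in MeCN at 0 °C exchange both aryl MOM acetals for trimethylsilyl groups through a bipyridinium salt, without free Brønsted acid. This gives the 4,6-bis(trimethylsilyl) ether F8.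
- TBAF buffered with AcOH in THF at 0 °C then removes the two aryl TMS groups and the TES group to give 19.

Further compounds
F1 | step 6 | 3,5-bis(methoxymethoxy)-2-(3-methylbut-2-en-1-yl)phenol | COCOc1cc(O)c(CC=C(C)C)c(OCOC)c1
F2 | step 6 | tert-butyl[3,5-bis(methoxymethoxy)-2-(3-methylbut-2-en-1-yl)phenoxy]dimethylsilane | COCOc1cc(O[Si](C)(C)C(C)(C)C)c(CC=C(C)C)c(OCOC)c1
F3 | step 6 | tert-butyl(2-{[(2R)-3,3-dimethyloxiran-2-yl]methyl}-3,5-bis(methoxymethoxy)phenoxy)dimethylsilane | COCOc1cc(O[Si](C)(C)C(C)(C)C)c(C[C@H]2OC2(C)C)c(OCOC)c1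
F4 | step 6 | (S)-2-[4,6-bis(methoxymethoxy)-2,3-dihydro-1-benzofuran-2-yl]propan-2-ol | COCOc1cc(OCOC)c2c(c1)O[C@H](C(C)(C)O)C2
F5 | step 9 | (2S)-7-bromo-4,6-bis(methoxymethoxy)-2-[2-(triethylsilyloxy)propan-2-yl]-2,3-dihydro-1-benzofuran | COCOc1cc(OCOC)c2c(c1Br)O[C@H](C(C)(C)O[Si](CC)(CC)CC)C2
F6 | step 9 | 1-[(2S)-4,6-bis(methoxymethoxy)-2-[2-(triethylsilyloxy)propan-2-yl]-2,3-dihydro-1-benzofuran-7-yl]-3-(4-methoxyphenyl)propan-1-ol (both carbinol epimers) | COCOc1cc(OCOC)c2c(c1C(O)CCc3ccc(OC)cc3)O[C@H](C(C)(C)O[Si](CC)(CC)CC)C2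
F7 | step 9 | 1-[(2S)-4,6-bis(methoxymethoxy)-5-(3-methylbut-2-en-1-yl)-2-[2-(triethylsilyloxy)propan-2-yl]-2,3-dihydro-1-benzofuran-7-yl]-3-(4-methoxyphenyl)propan-1-ol (both carbinol epimers) | COCOc1c(CC=C(C)C)c(OCOC)c2c(c1C(O)CCc3ccc(OC)cc3)O[C@H](C(C)(C)O[Si](CC)(CC)CC)C2
F8 | step 10 | 3-(4-methoxyphenyl)-1-[(2S)-5-(3-methylbut-2-en-1-yl)-2-[2-(triethylsilyloxy)propan-2-yl]-4,6-bis(trimethylsilyloxy)-2,3-dihydro-1-benzofuran-7-yl]propan-1-one | COc1ccc(CCC(=O)c2c(O[Si](C)(C)C)c(CC=C(C)C)c(O[Si](C)(C)C)c3c2O[C@H](C(C)(C)O[Si](CC)(CC)CC)C3)cc1
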